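**Unseen reagent.** No column in either run shows L, so I could not count what remained of it. I followed the sum E + J instead, which is what the asked conversion counts.

| setting | maple | ash | flask |
|---|---|---|---|
| Q | 0.30 M | 0.30 M | 0.30 M |
| D | 0.30 M | 0.30 M | 0.30 M |
| L | 0.75 M | 0.75 M | 0.750 M |
| G | 3 mM | 1.5 mM | 3.0 mM |
| remark | the very flask that is asked about, followed so far | run made earlier |  |
| time |  |  | 15 h |

| run | time / h | E / % | J / % |
|---|---|---|---|
| maple | 0.417 | 4.2 | 1.0 |
| maple | 0.833 | 6.7 | 1.1 |
| maple | 1.33 | 10.4 | 1.4 |
| maple | 1.50 | 10.0 | 2.2 |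
| maple | 2.00 | 11.2 | 2.9 |
| maple | 2.50 | 12.5 | 3.7 |
| maple | 3.00 | 14.1 | 4.7 |
| ash | 0.833 | 6.2 | 0 |
| ash | 1.50 | 9.8 | 1.5 |
| ash | 2.50 | 13.4 | 3.4 |
| ash | 3.00 | 14.2 | 4.2 |
| ash | 4.00 | 16.1 | 6.9 |
| ash | 5.00 | 17.2 | 8.5 |
| ash | 6.00 | 18.9 | 10.6 |

(each reading ± 0.5 percentage points)

- excess of E over J in the product at 50 min
- excess of E over J in the product at 15 h
- part of the Q and D charged together that has reacted at 15 h

- L is single-handed; Q and D are mirror images of each other, charged as a racemate, each of them at the stated concentration
- the numbers in the tables scatter by 0.5 percentage points (one standard deviation)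
- an excess is the difference of the two amounts in percent of their sum
- an excess is below zero if the other one leads
- the handed part of L does not stay in what it makes, so the products of the two hands are mirror images too

**What mattered.** I took the inputs in turn. G mattered little for the sum E + J: at 3.00 h, maple, with twice the G of ash, stood at 18.8% against 18.4% in ash, so I let ash extend maple for that sum. The split between E and J dropped out of the sum. The late pace of ash, from 3.00 h to 6.00 h, was a fraction 0.0370 h⁻¹ of the charge. Held flat to 15 h, it would give 62.8%; stopped at 6.00 h, 29.5%. So the decay of the pace was the number to know well.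

**Pace half-life.** Over the first 1.50 h, ash ran at 0.0753 h⁻¹. Between the middles of the two windows, the time in which the pace of E + J fell by a factor of 2, the pace half-life, read off these scattered readings of ash, came to 3.66 h. From 6.00 h to 15 h lay 2.46 such half-lives, and the pace at the start of them was 0.0278 h⁻¹. Summing that decaying pace, I expected 41.5% reacted.

**The forecast.** From the same runs it gave excesses of 78% at 50 min and 9% at 15 h, and 50% reacted (40% to 61%), the late rate “slowed somewhat by L consumption”. My figure stood 8.5 percentage points lower.

**The result.** Maple gave excesses of 81.0% and 6.38%, and 40.7% reacted.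

    L + Q → E (k = 7.00 × 10⁻⁵ L mol⁻¹ s⁻¹)
    L + D → J (k = 1.60 × 10⁻⁶ L mol⁻¹ s⁻¹)
    Q + G ⇌ D + G, rate k3*[G]*[Q] forward; the back reaction follows from the equilibrium constant (k = 0.00720 L mol⁻¹ s⁻¹)
    G → X (k = 6.10 × 10⁻⁸ s⁻¹)
    E ⇌ J (k = 5.30 × 10⁻⁵ s⁻¹)
    L → Z (k = 2.30 × 10⁻⁵ s⁻¹)

**The neighbour.** In maple, L, in effect the limiting reagent, stood at 14% of its charge at 15.0 h, less than the 50% of its charge left of Q. For the neighbour charged with 0.45 M of L, I kept the pace half-life of 3.66 h and scaled the pace by the charge of L, which gave 24.9%. That neighbour reacted 27.6%.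

All runs are simulated for substances that don't exist; scatter was added.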